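**Plan**
1. Retrosynthesis: the target is the C2-symmetric dehydrodimer of acacetin, so the C8–C8'' biaryl bond is cut first. Each half is then cut at O1–C2 and C4–C4a of ring C, which leads back to phloroglucinol and an aroylacetate.
2. Forward: ring C is fused onto ring A (step 1), O7 is capped as a benzyl ether (step 2) and C6 is blocked by iodine (step 3). Two identical flavones are then joined C8 to C8'' by oxidative phenol coupling (step 4), and one hydrogenolysis removes both iodines and both benzyl groups (step 5).
3. Enabling feature: in the phloroglucinol-type ring A, C8 stands para to the C5 hydroxyl and ortho to O7 and O1, so the C5 phenoxyl radical carries spin there. The only other spin-bearing C–H is C6, which iodine occupies. The step copies the presumed biosynthetic radical pairing of two flavone monomers.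
4. Stereochemistry: there is no stereocentre, and the hindered C8–C8'' axis arises in racemic form.

Key step: step 4

Assumption: the target SMILES carries no axial descriptor, so the racemate of the atropisomeric axis is taken as the target.

**Step 1**
Reactants: 1 phloroglucinol (benzene-1,3,5-triol); 2 ethyl 3-(4-methoxyphenyl)-3-oxopropanoate
Product: 4 acacetin (5,7-dihydroxy-4'-methoxyflavone), via diketone 3 (not isolated)
Conditions: neat melt (2 in excess), 240 °C (microwave or sand bath), N2, EtOH and H2O allowed to distil off
Reagents that add atoms: none
Why: Mentzer pyrone synthesis, in which thermal loss of ethanol from 2 C-acylates the very nucleophilic phloroglucinol to diketone 3, whose ortho hydroxyl adds to the aryl ketone and loses water to close ring C; the three C–H positions of 1 are equivalent, so only one flavone can form.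

**Step 2**
Reactants: 4 acacetin
Product: 5 7-O-benzylacacetin (7-benzyloxy-5-hydroxy-4'-methoxyflavone)
Conditions: BnBr (1.05 equiv), K2CO3 (1.2 equiv), acetone, reflux
Reagents that add atoms: benzyl bromide, BrCc1ccccc1
Why: Williamson ether synthesis, selective because the 7-OH is the acidic, vinylogous-acid hydroxyl, whereas the 5-OH is held in a hydrogen bond to the C4 carbonyl and is not alkylated under these mild conditions.

**Step 3**
Reactants: 5 7-O-benzylacacetin
Product: 6 7-O-benzyl-6-iodoacacetin (7-benzyloxy-5-hydroxy-6-iodo-4'-methoxyflavone)
Conditions: BnMe3N·ICl2 (1.05 equiv), CaCO3, CH2Cl2–MeOH, rt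
Reagents that add atoms: benzyltrimethylammonium dichloroiodate, C[N+](C)(C)Cc1ccccc1.Cl[I-]Cl
Why: Electrophilic aromatic iodination, which under neutral CaCO3-buffered conditions is known to go to C6 in 5-hydroxy-7-alkoxyflavones, ortho to the free C5 hydroxyl that its hydrogen bond to the C4 carbonyl holds away from C6, while ring B, C3 and C8 react more slowly.

**Step 4**
Reactants: 6 7-O-benzyl-6-iodoacacetin (two molecules)
Product: 8 (±)-7,7''-di-O-benzyl-6,6''-diiodo derivative of the target, via bis-dienone 7 (not isolated)
Conditions: VOF3 (1.5 equiv per 6), CF3CO2H–CH2Cl2 1:4, −20 → 0 °C, exclusion of light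
Reagents that add atoms: none
Why: Pentavalent vanadium takes one electron from the chelated C5 phenol of 6, the resulting phenoxyl radical holds its spin on O5, C4a, C6 and C8, and two such species join at C8 to give bis-dienone 7, which enolises at once to the biphenol 8 (two VOF3 are spent per new bond). The closest known reaction type is the VOF3-mediated para–para oxidative phenol coupling of 5-hydroxychroman-4-ones that carry a halogen blocking group ortho to the phenol, and the event is the laboratory copy of the presumed cytochrome P450 phenoxyl radical dimerisation that leads to 8,8''-biflavones. No ring is closed. No stereocentre remains, since the two sp3 carbons of 7 are lost on enolisation, and the tetra-ortho-substituted axis forms as a racemate because no chiral element is present. The step needs C8 over C6, C–C over C–O coupling and ring A over ring B and C3: iodine occupies C6, C4a is quaternary, the benzyl ether removes O7 as a second radical or aryl ether site and makes 6 soluble in CH2Cl2, O5 is buried between iodine and the C4 carbonyl, and ring B and C3 are conjugated to the pyrone carbonyl and too electron-poor to be oxidised. Low temperature, a short reaction time and a small excess of oxidant should hold back acid-promoted iodine migration and further oxidation of 8.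

**Step 5**
Reactants: 8 (±)-7,7''-di-O-benzyl-6,6''-diiodo derivative of the target
Product: 9 (±)-target
Conditions: H2 (1 atm), Pd/C (10 wt %), NaOAc (2.5 equiv), THF–MeOH, rt
Reagents that add atoms: none
Why: Catalytic hydrogenolysis, in which zerovalent palladium cleaves the weak aryl C–I bonds and the benzylic C–O bonds under the same mild conditions, NaOAc takes up the HI that would poison the catalyst, and the aryl methyl ethers and the flavone C2=C3 bond are known to survive hydrogen at 1 atm and room temperature.

**Compound list**
1 | phloroglucinol | Oc1cc(O)cc(O)c1 | starting material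
2 | ethyl 3-(4-methoxyphenyl)-3-oxopropanoate | CCOC(=O)CC(=O)c1ccc(OC)cc1 | starting material
3 | 1-(4-methoxyphenyl)-3-(2,4,6-trihydroxyphenyl)propane-1,3-dione (not isolated) | COc1ccc(cc1)C(=O)CC(=O)c1c(O)cc(O)cc1O | intermediate
4 | acacetin | COc1ccc(cc1)-c1cc(=O)c2c(O)cc(O)cc2o1 | intermediate
5 | 7-O-benzylacacetin | COc1ccc(cc1)-c1cc(=O)c2c(O)cc(OCc3ccccc3)cc2o1 | intermediate
6 | 7-O-benzyl-6-iodoacacetin | COc1ccc(cc1)-c1cc(=O)c2c(O)c(I)c(OCc3ccccc3)cc2o1 | intermediate
7 | C8–C8''-linked bis(cyclohexa-2,5-dienone) tautomer of 8 (not isolated; transient sp3 C8 and C8'', configuration not defined) | COc1ccc(cc1)C1=CC(=O)C2=C(O1)C(C(OCc1ccccc1)=C(I)C2=O)C1C(OCc2ccccc2)=C(I)C(=O)C2=C1OC(=CC2=O)c1ccc(OC)cc1 | intermediate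
8 | (±)-7,7''-di-O-benzyl-6,6''-diiodo derivative of the target | COc1ccc(cc1)-c1cc(=O)c2c(O)c(I)c(OCc3ccccc3)c(c2o1)-c1c(OCc2ccccc2)c(I)c(O)c2c(=O)cc(oc12)-c1ccc(OC)cc1 | intermediate
9 | (±)-target | COc1ccc(-c2cc(=O)c3c(O)cc(O)c(-c4c(O)cc(O)c5c(=O)cc(-c6ccc(OC)cc6)oc45)c3o2)cc1 | target

Total step count: 5. Longest linear sequence: 5.

**Steps most likely to fail**

Step 4. Electron transfer from the carbonyl-conjugated, iodine-bearing ring A may be too slow. In the acidic medium, iodine migration or loss, C–O coupling and over-oxidation may also compete. The fallback replaces the C–H/C–H oxidative coupling by a reductive C–I/C–I coupling.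
- It sets out from acacetin 4. Exhaustive benzylation (excess BnBr, K2CO3, DMF, 80 °C) should give 5,7-di-O-benzylacacetin F1.
- Electrophilic iodination goes to C8 in 5,7-dialkoxyflavones because C6 is flanked by two alkoxy groups. With I2, AgO2CCF3 in CH2Cl2 it should give 5,7-di-O-benzyl-8-iodoacacetin F2.
- Ullmann homocoupling (activated Cu bronze, DMF, 150 °C) should give the 5,5'',7,7''-tetra-O-benzyl derivative of the target, F3.
- Hydrogenolysis (H2, Pd/C, THF–MeOH) brings the route back at target 9.

Step 3. Iodination may stray to C8 or run on to double iodination, so that the blocking group ends up on the carbon that must stay free. The fallback gives up the halogen block and relies on the bias of the substrate itself. It sets out from 5, which is coupled directly under the step 4 conditions. The higher spin density para to O5, and the crowding of C6 between the metal-bound O5 and the benzyloxy group, should favour C8. The 6,8''- and 6,6''-linked isomers are removed by chromatography and crystallisation at the stage of the 7,7''-di-O-benzyl derivative of the target, F4. Hydrogenolysis (H2, Pd/C) then returns to the route at target 9.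

Step 5. Liberated iodide may poison the catalyst so that debenzylation stalls. Low solubility may slow the reaction, and long exposure may begin to saturate C2=C3. The fallback removes the helpers by two non-catalytic steps and sets out from 8.
- Lewis-acid debenzylation with a cation scavenger (BCl3, pentamethylbenzene, CH2Cl2, −78 °C) spares the 4'-methyl ethers and should give the 6,6''-diiodo derivative of the target, F5.
- Each iodine in this compound is flanked by two free hydroxyls and should be given up to sulfite (Na2SO3, aqueous DMF, 70 °C). This returns to the route at target 9.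

**Further compounds**
F1 | step 4 | 5,7-di-O-benzylacacetin | COc1ccc(cc1)-c1cc(=O)c2c(OCc3ccccc3)cc(OCc3ccccc3)cc2o1
F2 | step 4 | 5,7-di-O-benzyl-8-iodoacacetin | COc1ccc(cc1)-c1cc(=O)c2c(OCc3ccccc3)cc(OCc3ccccc3)c(I)c2o1
F3 | step 4 | 5,5'',7,7''-tetra-O-benzyl derivative of the target | COc1ccc(cc1)-c1cc(=O)c2c(OCc3ccccc3)cc(OCc3ccccc3)c(c2o1)-c1c(OCc2ccccc2)cc(OCc2ccccc2)c2c(=O)cc(oc12)-c1ccc(OC)cc1
F4 | step 3 | 7,7''-di-O-benzyl derivative of the target | COc1ccc(cc1)-c1cc(=O)c2c(O)cc(OCc3ccccc3)c(c2o1)-c1c(OCc2ccccc2)cc(O)c2c(=O)cc(oc12)-c1ccc(OC)cc1
F5 | step 5 | 6,6''-diiodo derivative of the target | COc1ccc(cc1)-c1cc(=O)c2c(O)c(I)c(O)c(c2o1)-c1c(O)c(I)c(O)c2c(=O)cc(oc12)-c1ccc(OC)cc1
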